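The slowness of the elm run, which by its readings took 8.00 min to bring target and side product to 97.0 % of the charged substrate, made me want to avoid building a slow rig for nothing, so before charging anything I had to know whether the vessel could matter.

| setting | elm | alder | cedar | violet | red | amber | ochre |
|---|---|---|---|---|---|---|---|
| substrate | 0.30 M | 0.20 M | 0.45 M | 0.30 M | 0.30 M | 0.30 M | 0.30 M (fed, over 4.00 min) |
| partner | 1.2 M | 1.2 M | 1.2 M | 1.20 M | 1.20 M | 1.20 M | 1.20 M |
| protic impurity | 0.060 M | 0.060 M | 0.060 M | 0.0600 M | 0.0600 M | 0.0600 M | 0.0600 M |
| remark | run made earlier | run made earlier | run made earlier | one stirred flow tank at steady state, fed with the mixture as stated, mean residence time 8.0 min | one stirred flow tank at steady state, fed with the mixture as stated, mean residence time 80.0 min | everything together in a closed stirred flask, run for 8.0 min | a stirred flask in which substrate is dosed at a steady rate over 4.00 min without added volume, worked up at 8.0 min |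
| time |  |  |  |  |  | 8.0 min | 8.0 min |

- elm (time / min: target / %, side product / %): 0.667: 10, 15; 1.33: 14, 27; 2.50: 26, 41; 4.00: 28, 50; 8.00: 36, 61
- alder (time / min: target / %, side product / %): 0.417: 7, 11; 1.33: 15, 27; 2.00: 19, 36; 3.00: 25, 46; 5.00: 32, 57
- cedar (time / min: target / %, side product / %): 0.417: 7, 9; 0.667: 8, 14; 1.33: 15, 27; 2.50: 19, 38; 5.00: 30, 51

(scatter of a reading: 1.5 percentage points)

- the stated concentrations are those of everything mixed, before any reaction; amounts are the same in each set-up
- the feed brings no volume worth counting
- the earlier runs were made in a closed, stirred flask

- the set-up with the highest share of target in all that became target or side product, at the outlet or at the end ("none" if the first two lie within 2 percentage points) (violet / red / amber / ochre / none)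
- share of target in all that became target or side product, at the outlet or at the end, violet
- share of target in all that became target or side product, at the outlet or at the end, red
- share of target in all that became target or side product, at the outlet or at the end, amber
- share of target in all that became target or side product, at the outlet or at the end, ochre

I treated the two products as two decay channels of one level: if both leave the same pool by first-order steps, their rates keep a constant ratio, the selectivity factor, however a fast step before them fills that pool. The last readings tested this, giving a target share of 37.1 % in elm, 36.0 % in alder and 37.0 % in cedar, while [substrate] went from 0.20 M to 0.45 M. That spread of 1.1 percentage points is smaller than the margin of 2 points, and a single reading scatters by 1.5 points. Pooling those readings gave 36.7 %, which I carried as the branching share, target over target plus side product. I therefore decided to charge amber, the plain closed flask, first, and to expect from the tanks and the dosing line no share that differed from it by the margin.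

The forecast gave 36.5 % for violet, 36.5 % for red, 36.5 % for amber and 36.5 % for ochre, with none as the best set-up, on the ground that “Dosing, back-mixing and residence time change substrate level and conversion, but not the ratio of the two rates.” My share stood higher by 0.2 points.

The flasks gave 35.5 % in violet, 35.5 % in red, 35.5 % in amber and 35.5 % in ochre, so the best set-up came out as none.

    substrate + partner ⇌ adduct (K = 1.43 L mol⁻¹, k = 0.910 L mol⁻¹ s⁻¹)
    adduct → target (k = 0.00400 s⁻¹)
    partner + protic impurity → quenched reagent (k = 0.0190 L mol⁻¹ s⁻¹)
    adduct → side product (k = 0.00726 s⁻¹)

In amber at 8.00 min, adduct was used for side product 1.8 times as fast as for target. That ratio makes target 35.5 % of what adduct gave by these two steps. Applied to the 95.1 % of substrate that had become product in amber by 8.00 min, my 36.7 % gives 34.9 % of target, and the flask held 33.8 %. Applied to the same amber mixture read at 20 min, it gives 36.7 %, and that flask held 35.5 %.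

(The earlier runs and the new flask were generated by integration on assumed constants, noise included.)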